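The plan cuts the C17–C18 bond of the nine-membered azonane (ring E). Carbinol carbon C18 lies between methyl-bearing C19 and a plain C16H2–C17H2 arm. That arm ends at C14, the quaternary carbon carrying the acetoxymethyl group, so the bond can come from an aldehyde and a carboxylic acid one carbon longer. In one operation, cathodically renewed chromium converts the N-acyloxyphthalimide ester of 37 into a primary alkylchromium that adds to the α-methyl aldehyde on nitrogen. Ring E closes and C18 is set. Precursor 37 is the tetracyclic lactam (rings A–D) with six stereocentres, methyl ester and acetate in place. Its nitrogen side chain is installed at the very start.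

Key step: step 26

**Atom labels (kept for all intermediates)**
- C1 = CH bearing CO2Me; C2 = adjacent ring CH2; C3 = quaternary carbon α to lactam carbonyl C4.
- C5 = ring NCH2; C6 = adjacent CH; C7, C8 = CH2CH2 bridge.
- C9=C10 = tetrasubstituted alkene (C10 on C3); C11 = ring-fusion CH; C12, C13 = cyclopentene CH2CH2.
- C14 = quaternary carbon bearing C15H2O; C16, C17 = CH2CH2 arm.
- C18 = carbinol; C19 = CH(C20H3); C21 = side-chain NCH2; C22 = carboxyl carbon lost as CO2.

**Rings**
- A (C1, C2, C3, C10, C11); B (C9–C13); C (C3, C10, C9, C8, C7, C6, C14).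
- D (lactam: C3, C4, N, C5, C6, C14); E (azonane).
- J = temporary cyclohexene (C14, C6, C7, C22, C17, C16).

**Abbreviations:** R = (R)-3-(benzyloxy)-2-methylpropyl; Ns = 2-nitrobenzenesulfonyl. In these labels 39 is (1R,3R,6S,11R,14R,18R,19R).

Assumption: the (R)-oxazaborolidinium ion of step 8 is taken to expose the face of enal 12 that gives the drawn C6/C14 configuration. If the sense proves opposite, the equally available (S)-catalyst is used.

Remark 1: the (S)-hydroxy ester 1 is required, because its ester carbon becomes C21 and its CH2O carbon becomes C18.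

Remark 2: 19 is drawn as the aldehyde tautomer. C3 in 19 and C1 in 21–28 are configurationally labile and are left undefined.

## Route

Step 1
Reactants: 1 methyl (S)-3-hydroxy-2-methylpropanoate
Product: 2 methyl (S)-3-(benzyloxy)-2-methylpropanoate
Conditions: BnOC(=NH)CCl3, TfOH (cat.), CH2Cl2–cyclohexane, 0 °C → rt
Reagents that add atoms: benzyl 2,2,2-trichloroacetimidate, N=C(OCc1ccccc1)C(Cl)(Cl)Cl
Why: Acid-catalysed O-benzylation with a trichloroacetimidate needs no base, so the β-hydroxy ester neither eliminates nor racemises at C19.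

Step 2
Reactants: 2 methyl (S)-3-(benzyloxy)-2-methylpropanoate
Product: 3 (R)-3-(benzyloxy)-2-methylpropan-1-ol
Conditions: LiAlH4, Et2O, 0 °C
Reagents that add atoms: none
Why: Hydride reduction of the ester gives the primary alcohol whose carbon becomes C21, and the stereocentre is not touched.

Step 3
Reactants: 4 2-nitrobenzenesulfonyl chloride; 5 allylamine
Product: 6 N-allyl-2-nitrobenzenesulfonamide
Conditions: Et3N, CH2Cl2, 0 °C → rt
Reagents that add atoms: none
Why: Sulfonylation of the primary amine gives an acidic NH sulfonamide that can be alkylated once and later cleaved by thiolate.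

Step 4
Reactants: 3 (R)-3-(benzyloxy)-2-methylpropan-1-ol; 6 N-allyl-2-nitrobenzenesulfonamide
Product: 7 (R)-N-allyl-N-[3-(benzyloxy)-2-methylpropyl]-2-nitrobenzenesulfonamide
Conditions: PPh3, DIAD, THF, 0 °C → rt
Reagents that add atoms: none
Why: The Fukuyama–Mitsunobu alkylation forms the N–C21 bond at a primary carbon under neutral conditions, so C19 keeps its configuration.

Step 5
Reactants: 7 N-allyl sulfonamide; 8 methyl vinyl ketone
Product: 9 (R,E)-N-[3-(benzyloxy)-2-methylpropyl]-2-nitro-N-(4-oxopent-2-en-1-yl)benzenesulfonamide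
Conditions: second-generation Hoveyda–Grubbs catalyst (3 mol %), CH2Cl2, 40 °C
Reagents that add atoms: none
Why: Cross metathesis of a terminal alkene with an electron-poor vinyl ketone is selective for the E-enone.

Step 6
Reactants: 9 E-enone sulfonamide
Product: 10 (R,E)-N-[3-(benzyloxy)-2-methylpropyl]-2-nitro-N-[4-(triisopropylsilyloxy)penta-2,4-dien-1-yl]benzenesulfonamide
Conditions: TIPSOTf, Et3N, CH2Cl2, −78 → 0 °C
Reagents that add atoms: triisopropylsilyl trifluoromethanesulfonate, CC(C)[Si](OS(=O)(=O)C(F)(F)F)(C(C)C)C(C)C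
Why: Soft enolisation (silyl triflate and amine) removes a methyl proton of the enone and gives the cross-conjugated 2-silyloxy diene with the E-alkene retained.

Step 7
Reactants: 11 methyl 4-oxobutanoate
Product: 12 methyl 3-formylbut-3-enoate
Conditions: aq. CH2O, pyrrolidine (10 mol %), propionic acid (10 mol %), i-PrOH, 45 °C
Reagents that add atoms: formaldehyde, C=O
Why: Amine-catalysed Mannich condensation and elimination (α-methylenation of an aldehyde) gives the 2-substituted acrolein holding C3, C4, C14, C15 and C16.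

Step 8
Reactants: 10 2-silyloxy diene; 12 methyl 3-formylbut-3-enoate
Product: 13 Diels–Alder adduct: ring J cyclohexene with the C22(OTIPS)=C7 enol ether, quaternary C14 (CHO and CH2CO2Me) and C6 (CH2N(Ns)R), CHO cis to C5
Conditions: (R)-3,3-diphenyl-1-(o-tolyl)tetrahydro-1H,3H-pyrrolo[1,2-c][1,3,2]oxazaborole (20 mol %), Tf2NH (18 mol %), CH2Cl2, −78 → −40 °C
Reagents that add atoms: none
Why: In this enantioselective Diels–Alder reaction the 2-silyloxy ("para") and 1-alkyl ("ortho") groups of 10 direct the same regiochemistry, the endo transition state places C15HO cis to C5, and the formyl-bound chiral cation selects the enal face, which sets C14 and C6.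

Step 9
Reactants: 13 Diels–Alder adduct
Product: 15 spiro-γ-lactone on ring J (C4 carbonyl bound to the C15 oxygen), via hydroxy ester 14 (not isolated)
Conditions: NaBH4, MeOH–THF, −20 °C → rt
Reagents that add atoms: none
Why: Chemoselective borohydride reduction of the aldehyde is followed by lactonisation of the γ-hydroxy ester, which the quaternary C14 favours, and the silyl enol ether and nitroarene are untouched.

Step 10
Reactants: 15 spiro-γ-lactone
Product: 17 trans-fused bicyclic δ-lactam (rings D and J) bearing free C15H2OH, via amino lactone 16 (not isolated)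
Conditions: PhSH, K2CO3, DMF, rt → 50 °C
Reagents that add atoms: none
Why: Thiolate cleavage of the nitrobenzenesulfonamide (nucleophilic aromatic substitution, then loss of SO2) frees the secondary amine, which opens the lactone at C4 to the more stable trans-fused six-membered lactam.

Step 11
Reactants: 17 bicyclic hydroxy lactam
Product: 18 C15 tert-butyldiphenylsilyl ether of 17
Conditions: TBDPSCl, imidazole, DMAP (cat.), DMF, 40 °C
Reagents that add atoms: tert-butyl(chloro)diphenylsilane, CC(C)(C)[Si](Cl)(c1ccccc1)c1ccccc1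
Why: Silylation gives an acid- and base-stable ether whose bulk on the axial C15 also reinforces the facial bias used in steps 13 and 21.

Step 12
Reactants: 18 silyl-protected bicyclic lactam
Product: 19 C3-formyl lactam (C10 installed as CHO)
Conditions: LDA (2.2 equiv), THF, −78 °C; HCO2Et; aq. NH4Cl
Reagents that add atoms: ethyl formate, CCOC=O
Why: The crossed Claisen condensation (formylation) is clean because 18 has no C–H acid other than C3H2, and the product enolate protects itself from over-reaction.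

Step 13
Reactants: 19 C3-formyl lactam; 20 trimethyl 2-phosphonoacrylate
Product: 21 lactam with quaternary C3 bearing C10HO (cis to C15 and C7) and the C2H2–C1H(PO(OMe)2)CO2Me chain
Conditions: DBU (10 mol %), MeCN, 0 °C
Reagents that add atoms: none
Why: In this Michael addition of the soft formyl-lactam enolate to a doubly activated acrylate, the axial C15H2OSi group on C14 of the rigid trans-fused bicycle blocks one face, so C2 enters anti to it and quaternary C3 is fixed.

Step 14
Reactants: 21 quaternary formyl lactam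
Product: 22 monocyclic lactam (ring D) with C7HO on C6 and the C16–C17–C22O2H arm on C14
Conditions: O3, CH2Cl2, −78 °C; Me2S; aq. citric acid
Reagents that add atoms: ozone, [O-][O+]=O
Why: Ozonolysis of the electron-rich silyl enol ether opens ring J and differentiates its ends, since the silyloxy carbon C22 becomes the acid and C7 the aldehyde.

Step 15
Reactants: 22 aldehyde acid
Product: 23 C22 benzyl ester of 22
Conditions: BnOC(=NH)CCl3, CH2Cl2, rt
Reagents that add atoms: benzyl 2,2,2-trichloroacetimidate, N=C(OCc1ccccc1)C(Cl)(Cl)Cl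
Why: The acid itself promotes this imidate esterification, so no base is present that could epimerise C6 next to the C7 aldehyde.

Step 16
Reactants: 23 benzyl ester dialdehyde
Product: 24 C6-vinyl lactam (C7H=C8H2) with C10HO retained
Conditions: Zn, CH2I2, Ti(OiPr)4, THF, 0 °C → rt
Reagents that add atoms: diiodomethane, ICI
Why: This non-basic gem-dizinc/titanium carbonyl methylenation (Takai–Lombardo type) is aldehyde-selective, spares the acidic phosphonoacetate and C6, and should react at the secondary C7 aldehyde rather than at C10HO, which is buried between two quaternary carbons.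

Step 17
Reactants: 24 C6-vinyl C10-aldehyde; 25 1,2-bis(trimethylsilyloxy)cyclobutene
Product: 27 2-substituted cyclopentane-1,3-dione (ring B on C3), via silyloxycyclobutanone adduct 26 (not isolated)
Conditions: BF3·OEt2, CH2Cl2, −78 °C → rt; then TFA
Reagents that add atoms: none
Why: In this geminal acylation a Mukaiyama aldol addition of 25 to the non-enolisable aldehyde gives 26, and an acid-induced 1,2-acyl shift (pinacol-type ring expansion) makes the former aldehyde carbon C10 of a 1,3-dione with C9 and C11 as ketones.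

Step 18
Reactants: 27 1,3-dione
Product: 28 β-triflyloxy enone (C9–OTf, C9=C10, C11=O)
Conditions: Tf2O, Et3N, CH2Cl2, −78 °C
Reagents that add atoms: trifluoromethanesulfonic anhydride, O=S(=O)(OS(=O)(=O)C(F)(F)F)C(F)(F)F
Why: O-Sulfonylation of the acidic dione gives one product, because rotation about C3–C10 interchanges the two carbonyl groups.

Step 19
Reactants: 28 β-triflyloxy enone
Product: 29 bicyclic dienyl triflate spiro-fused at C3 (rings A and B; C9(OTf)=C10–C11=C1–CO2Me)
Conditions: NaH, THF, 0 °C → rt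
Reagents that add atoms: none
Why: In this intramolecular Horner–Wadsworth–Emmons olefination the phosphonoacetate anion attacks the C11 ketone in a 5-exo mode (attack at C9 would be 5-endo), which closes ring A and removes the only ketone before hydroboration.

Step 20
Reactants: 29 dienyl triflate
Product: 31 tetracyclic diene ester (rings A–D; C9=C10–C11=C1–CO2Me), via B-alkyl-9-BBN borane 30 (not isolated)
Conditions: 9-BBN-H, THF, rt; then PdCl2(dppf) (10 mol %), AsPh3, Cs2CO3, DMF–THF–H2O, slow addition, 50 °C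
Reagents that add atoms: 9-borabicyclo[3.3.1]nonane, B1C2CCCC1CCC2 (carried only by 30)
Why: In this intramolecular B-alkyl Suzuki–Miyaura coupling the borane adds only to the monosubstituted vinyl group (boron at C8), and zerovalent palladium joins C8 to the C9 triflate under dilution, which closes the seven-membered ring C across the cis C3/C6 positions.

Step 21
Reactants: 31 tetracyclic diene ester
Product: 32 tetracyclic lactam with C1–H and C11–H set (1R,11R), C9=C10 retained
Conditions: [Ir(cod)(PCy3)(py)]BArF (20 mol %), H2 (60 bar), CH2Cl2, rt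
Reagents that add atoms: none
Why: Homogeneous hydrogenation with a cationic iridium catalyst is known to saturate only the ester-bound alkene of fully substituted conjugated diene esters, and syn delivery to the flat diene from the lactam-carbonyl (C4) face, opposite C14 and its silyloxymethyl group, sets both hydrogens cis.

Step 22
Reactants: 32 silyl ether
Product: 33 C15 acetate
Conditions: Bu4NF, Ac2O, THF, rt
Reagents that add atoms: acetic anhydride, CC(=O)OC(C)=O
Why: Fluoride desilylation in the presence of the anhydride traps the C15 alkoxide at once as the acetate, so it cannot lactonise onto the C22 ester, and the acetate-buffered medium spares C1.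

Step 23
Reactants: 33 acetate dibenzyl compound
Product: 34 hydroxy acid (C18H2OH, C22O2H)
Conditions: H2 (1 bar), Pd/C, EtOAc, rt
Reagents that add atoms: none
Why: Hydrogenolysis cleaves the benzyl ester and the benzyl ether together, while the hindered tetrasubstituted alkene is not reduced.

Step 24
Reactants: 34 hydroxy acid
Product: 35 aldehyde acid (C18HO)
Conditions: Dess–Martin periodinane, CH2Cl2, 0 °C
Reagents that add atoms: none
Why: The Dess–Martin oxidation needs no base and tolerates the free acid, so the aldehyde forms without epimerisation at C19.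

Step 25
Reactants: 35 aldehyde acid; 36 N-hydroxyphthalimide
Product: 37 aldehyde and N-acyloxyphthalimide ester of the tetracyclic lactam
Conditions: DIC, CH2Cl2, 0 °C → rt (no amine)
Reagents that add atoms: none
Why: Carbodiimide esterification activates only the C22 acid, and the amine-free medium keeps the α-methyl aldehyde configurationally intact.

Step 26
Reactants: 37 aldehyde N-acyloxyphthalimide ester
Product: 39 target CNP0296366.1, via trimethylsilyl ether 38 (not isolated)
Conditions: undivided cell, Zn anode, Ni-foam cathode, CrCl3 (30 mol %), TMSCl (3 equiv), Bu4NPF6 (0.1 M), DMF–THF, constant current (about 2.5 F/mol), 37 added by syringe pump (final 2 mM), rt; then aq. citric acid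
Reagents that add atoms: chlorotrimethylsilane, C[Si](C)(C)Cl (carried only by 38)
Why: Proposed new method: divalent chromium, renewed at the cathode from CrCl3, transfers an electron to the phthalimide ester, which loses phthalimide anion and CO2 to leave the C17 primary radical; a second divalent chromium traps it as a nucleophilic alkylchromium that adds to the C18 aldehyde, and TMSCl frees the metal as silyl ether 38. The closest known reactions are the intermolecular chromium-mediated decarboxylative Nozaki–Hiyama–Kishi-type alkylation of aldehydes with redox-active esters and the electroreductive chromium-catalysed Nozaki–Hiyama–Kishi coupling, neither of which has been used for a medium ring. Ring E closes by a 9-exo-trig addition to the carbonyl group, helped by the rigid bicyclic lactam, which holds the C16–C17 arm of C14 over the nitrogen bridge next to the N-side chain. C18 is set by Felkin–Anh approach anti to the C21H2N substituent of C19, which places the hydroxyl syn to the methyl group. Radical capture must outrun hydrogen transfer and intermolecular addition, which slow addition of 37 to a pool of divalent chromium secures, and the aldehyde must be the only electrophile, which the inertness of alkylchromium reagents towards esters, acetate, lactam and the tetrasubstituted alkene secures. The base-free medium keeps C19 and C1 from epimerising.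

## Compound list

1 | methyl (S)-3-hydroxy-2-methylpropanoate | COC(=O)[C@@H](C)CO | starting material
2 | methyl (S)-3-(benzyloxy)-2-methylpropanoate | COC(=O)[C@@H](C)COCc1ccccc1 | intermediate
3 | (R)-3-(benzyloxy)-2-methylpropan-1-ol | OC[C@@H](C)COCc1ccccc1 | intermediate
4 | 2-nitrobenzenesulfonyl chloride | O=S(=O)(Cl)c1ccccc1[N+](=O)[O-] | starting material
5 | allylamine | C=CCN | starting material
6 | N-allyl-2-nitrobenzenesulfonamide | C=CCNS(=O)(=O)c1ccccc1[N+](=O)[O-] | intermediate
7 | (R)-N-allyl-N-[3-(benzyloxy)-2-methylpropyl]-2-nitrobenzenesulfonamide | C=CCN(C[C@@H](C)COCc1ccccc1)S(=O)(=O)c1ccccc1[N+](=O)[O-] | intermediate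
8 | methyl vinyl ketone | CC(=O)C=C | starting material
9 | (R,E)-N-[3-(benzyloxy)-2-methylpropyl]-2-nitro-N-(4-oxopent-2-en-1-yl)benzenesulfonamide | CC(=O)/C=C/CN(C[C@@H](C)COCc1ccccc1)S(=O)(=O)c1ccccc1[N+](=O)[O-] | intermediate
10 | (R,E)-N-[3-(benzyloxy)-2-methylpropyl]-2-nitro-N-[4-(triisopropylsilyloxy)penta-2,4-dien-1-yl]benzenesulfonamide | C=C(O[Si](C(C)C)(C(C)C)C(C)C)/C=C/CN(C[C@@H](C)COCc1ccccc1)S(=O)(=O)c1ccccc1[N+](=O)[O-] | intermediate
11 | methyl 4-oxobutanoate | COC(=O)CCC=O | starting material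
12 | methyl 3-formylbut-3-enoate | COC(=O)CC(=C)C=O | intermediate
13 | Diels–Alder adduct (ring J; C14 with CHO and CH2CO2Me; C6 with CH2N(Ns)R; CHO cis to C5) | COC(=O)C[C@@]1(C=O)CCC(O[Si](C(C)C)(C(C)C)C(C)C)=C[C@@H]1CN(C[C@@H](C)COCc2ccccc2)S(=O)(=O)c2ccccc2[N+](=O)[O-] | intermediate
14 | hydroxy ester (C15H2OH) | COC(=O)C[C@@]1(CO)CCC(O[Si](C(C)C)(C(C)C)C(C)C)=C[C@@H]1CN(C[C@@H](C)COCc2ccccc2)S(=O)(=O)c2ccccc2[N+](=O)[O-] | intermediate
15 | spiro-γ-lactone on ring J | O=C1C[C@@]2(CO1)CCC(O[Si](C(C)C)(C(C)C)C(C)C)=C[C@@H]2CN(C[C@@H](C)COCc3ccccc3)S(=O)(=O)c3ccccc3[N+](=O)[O-] | intermediate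
16 | amino lactone | O=C1C[C@@]2(CO1)CCC(O[Si](C(C)C)(C(C)C)C(C)C)=C[C@@H]2CNC[C@@H](C)COCc3ccccc3 | intermediate
17 | trans-fused bicyclic δ-lactam (rings D and J), C15H2OH axial | O=C1C[C@@]2(CO)CCC(O[Si](C(C)C)(C(C)C)C(C)C)=C[C@@H]2CN1C[C@@H](C)COCc3ccccc3 | intermediate
18 | C15 TBDPS ether of 17 | O=C1C[C@@]2(CO[Si](c3ccccc3)(c3ccccc3)C(C)(C)C)CCC(O[Si](C(C)C)(C(C)C)C(C)C)=C[C@@H]2CN1C[C@@H](C)COCc3ccccc3 | intermediate
19 | C3-formyl lactam (aldehyde tautomer) | O=C1C(C=O)[C@@]2(CO[Si](c3ccccc3)(c3ccccc3)C(C)(C)C)CCC(O[Si](C(C)C)(C(C)C)C(C)C)=C[C@@H]2CN1C[C@@H](C)COCc3ccccc3 | intermediate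
20 | trimethyl 2-phosphonoacrylate | C=C(C(=O)OC)P(=O)(OC)OC | starting material
21 | quaternary C3 lactam (C10HO cis to C15; phosphonoacetate chain trans) | O=C1[C@@](C=O)(CC(C(=O)OC)P(=O)(OC)OC)[C@@]2(CO[Si](c3ccccc3)(c3ccccc3)C(C)(C)C)CCC(O[Si](C(C)C)(C(C)C)C(C)C)=C[C@@H]2CN1C[C@@H](C)COCc3ccccc3 | intermediate
22 | ring D lactam with C7HO and C22O2H | O=C1[C@@](C=O)(CC(C(=O)OC)P(=O)(OC)OC)[C@@](CO[Si](c2ccccc2)(c2ccccc2)C(C)(C)C)(CCC(=O)O)[C@H](C=O)CN1C[C@@H](C)COCc2ccccc2 | intermediate
23 | C22 benzyl ester of 22 | O=C1[C@@](C=O)(CC(C(=O)OC)P(=O)(OC)OC)[C@@](CO[Si](c2ccccc2)(c2ccccc2)C(C)(C)C)(CCC(=O)OCc2ccccc2)[C@H](C=O)CN1C[C@@H](C)COCc2ccccc2 | intermediate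
24 | C6-vinyl C10-aldehyde | O=C1[C@@](C=O)(CC(C(=O)OC)P(=O)(OC)OC)[C@@](CO[Si](c2ccccc2)(c2ccccc2)C(C)(C)C)(CCC(=O)OCc2ccccc2)[C@H](C=C)CN1C[C@@H](C)COCc2ccccc2 | intermediate
25 | 1,2-bis(trimethylsilyloxy)cyclobutene | C[Si](C)(C)OC1=C(O[Si](C)(C)C)CC1 | starting material
26 | 2-silyloxycyclobutanone aldol adduct (new centres undefined) | O=C1[C@@](C(O)C2(O[Si](C)(C)C)CCC2=O)(CC(C(=O)OC)P(=O)(OC)OC)[C@@](CO[Si](c2ccccc2)(c2ccccc2)C(C)(C)C)(CCC(=O)OCc2ccccc2)[C@H](C=C)CN1C[C@@H](C)COCc2ccccc2 | intermediate
27 | 2-substituted cyclopentane-1,3-dione (ring B) | O=C1[C@@](C2C(=O)CCC2=O)(CC(C(=O)OC)P(=O)(OC)OC)[C@@](CO[Si](c2ccccc2)(c2ccccc2)C(C)(C)C)(CCC(=O)OCc2ccccc2)[C@H](C=C)CN1C[C@@H](C)COCc2ccccc2 | intermediate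
28 | β-triflyloxy enone | O=C1[C@@](C2=C(OS(=O)(=O)C(F)(F)F)CCC2=O)(CC(C(=O)OC)P(=O)(OC)OC)[C@@](CO[Si](c2ccccc2)(c2ccccc2)C(C)(C)C)(CCC(=O)OCc2ccccc2)[C@H](C=C)CN1C[C@@H](C)COCc2ccccc2 | intermediate
29 | dienyl triflate (rings A, B, D) | O=C1[C@@]2(CC(C(=O)OC)=C3CCC(OS(=O)(=O)C(F)(F)F)=C32)[C@@](CO[Si](c2ccccc2)(c2ccccc2)C(C)(C)C)(CCC(=O)OCc2ccccc2)[C@H](C=C)CN1C[C@@H](C)COCc2ccccc2 | intermediate
30 | B-alkyl-9-BBN borane (boron on C8) | O=C1[C@@]2(CC(C(=O)OC)=C3CCC(OS(=O)(=O)C(F)(F)F)=C32)[C@@](CO[Si](c2ccccc2)(c2ccccc2)C(C)(C)C)(CCC(=O)OCc2ccccc2)[C@H](CCB2C3CCCC2CCC3)CN1C[C@@H](C)COCc2ccccc2 | intermediate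
31 | tetracyclic diene ester (rings A–D) | COC(=O)C=1C[C@@]23C(=O)N(C[C@@H](C)COCc4ccccc4)C[C@@H](CCC5=C2C=1CC5)[C@]3(CO[Si](c1ccccc1)(c1ccccc1)C(C)(C)C)CCC(=O)OCc1ccccc1 | intermediate
32 | tetracyclic lactam, C1 and C11 set | COC(=O)[C@@H]1C[C@@]23C(=O)N(C[C@@H](C)COCc4ccccc4)C[C@@H](CCC5=C2[C@@H]1CC5)[C@]3(CO[Si](c1ccccc1)(c1ccccc1)C(C)(C)C)CCC(=O)OCc1ccccc1 | intermediate
33 | C15 acetate | COC(=O)[C@@H]1C[C@@]23C(=O)N(C[C@@H](C)COCc4ccccc4)C[C@@H](CCC5=C2[C@@H]1CC5)[C@]3(COC(C)=O)CCC(=O)OCc1ccccc1 | intermediate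
34 | hydroxy acid | COC(=O)[C@@H]1C[C@@]23C(=O)N(C[C@@H](C)CO)C[C@@H](CCC5=C2[C@@H]1CC5)[C@]3(COC(C)=O)CCC(=O)O | intermediate
35 | aldehyde acid | COC(=O)[C@@H]1C[C@@]23C(=O)N(C[C@@H](C)C=O)C[C@@H](CCC5=C2[C@@H]1CC5)[C@]3(COC(C)=O)CCC(=O)O | intermediate
36 | N-hydroxyphthalimide | O=C1c2ccccc2C(=O)N1O | starting material
37 | aldehyde and N-acyloxyphthalimide ester of the tetracyclic lactam | COC(=O)[C@@H]1C[C@@]23C(=O)N(C[C@@H](C)C=O)C[C@@H](CCC5=C2[C@@H]1CC5)[C@]3(COC(C)=O)CCC(=O)ON6C(=O)c7ccccc7C6=O | intermediate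
38 | C18 trimethylsilyl ether of the target | COC(=O)[C@@H]1C[C@@]23C(=O)N4C[C@@H](CCC5=C2[C@@H]1CC5)[C@]3(COC(C)=O)CC[C@@H](O[Si](C)(C)C)[C@H](C)C4 | intermediate
39 | CNP0296366.1 | COC(=O)[C@@H]1C[C@@]23C(=O)N4C[C@@H](CCC5=C2[C@@H]1CC5)[C@]3(COC(C)=O)CC[C@@H](O)[C@H](C)C4 | target

## Step count and risks

Total steps: 26. Longest linear sequence: 24 (steps 1, 2, 4–6, 8–26).

Steps most likely to fail:

1. **Step 26.** The C17 radical may be quenched by hydrogen transfer before chromium captures it. The alkylchromium may be protonated or add intermolecularly. The facial selectivity at C18 may be poor within the ring-closing transition state. The fallback keeps the same bond but uses known reactions and sets out from 37. Visible-light iododecarboxylation of the phthalimide ester (LiI, catalytic PPh3, blue light) gives the primary iodide aldehyde F1. An intramolecular Barbier reaction with SmI2 (catalytic NiI2, THF, high dilution) then joins C17 to C18 and returns to 39.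

2. **Step 17.** Addition to the buried aldehyde may be too slow, or the acyl shift may give way to retro-aldol cleavage or elimination. The fallback sets out from 24 and builds ring C before ring B.
   - Allylboration with allylboronic acid pinacol ester gives the homoallylic alcohol F2.
   - Ring-closing metathesis (second-generation Grubbs catalyst) of the allyl and C6-vinyl groups gives the cycloheptenol F3.
   - Diimide saturates C7=C8 to the cycloheptanol F4.
   - Dess–Martin oxidation gives the ring C ketone F5, which can enolise only towards C9.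
   - KHMDS (two equivalents, the first taken up by the phosphonoacetate) and N-(5-chloro-2-pyridyl)triflimide give the vinyl triflate F6.
   - Carbonylative Stille coupling with tributyl(vinyl)stannane under CO (Pd(PPh3)4, LiCl) gives the divinyl ketone F7.
   - An acid-promoted Nazarov cyclisation gives the cyclopentenone F8.
   - The Horner–Wadsworth–Emmons closure under the conditions of step 19 returns to 31, so steps 18 and 20 are bypassed.

3. **Step 20.** Protodeboronation, β-hydride elimination or oligomerisation may outrun the closure of the bridged seven-membered ring. The fallback sets out from 29. Stille coupling with tributyl(vinyl)stannane (Pd(PPh3)4, LiCl) gives the C9-vinyl triene F9. Ring-closing metathesis with the C6-vinyl group (second-generation Hoveyda–Grubbs catalyst) gives the cycloheptadiene F10. Diimide, which reduces only the disubstituted C7=C8 alkene, returns to 31.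

## Further compounds

F1 | step 26 | primary iodide aldehyde (iodine on C17) | COC(=O)[C@@H]1C[C@@]23C(=O)N(C[C@@H](C)C=O)C[C@@H](CCC5=C2[C@@H]1CC5)[C@]3(COC(C)=O)CCI
F2 | step 17 | homoallylic alcohol at C10 (carbinol undefined) | O=C1[C@@](C(O)CC=C)(CC(C(=O)OC)P(=O)(OC)OC)[C@@](CO[Si](c2ccccc2)(c2ccccc2)C(C)(C)C)(CCC(=O)OCc2ccccc2)[C@H](C=C)CN1C[C@@H](C)COCc2ccccc2
F3 | step 17 | cycloheptenol (ring C closed, C7=C8) | COC(=O)C(P(=O)(OC)OC)C[C@@]12C(=O)N(C[C@@H](C)COCc3ccccc3)C[C@@H](C=CCC1O)[C@]2(CO[Si](c1ccccc1)(c1ccccc1)C(C)(C)C)CCC(=O)OCc1ccccc1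
F4 | step 17 | cycloheptanol | COC(=O)C(P(=O)(OC)OC)C[C@@]12C(=O)N(C[C@@H](C)COCc3ccccc3)C[C@@H](CCCC1O)[C@]2(CO[Si](c1ccccc1)(c1ccccc1)C(C)(C)C)CCC(=O)OCc1ccccc1
F5 | step 17 | ring C ketone (C10=O) | COC(=O)C(P(=O)(OC)OC)C[C@@]12C(=O)N(C[C@@H](C)COCc3ccccc3)C[C@@H](CCCC1=O)[C@]2(CO[Si](c1ccccc1)(c1ccccc1)C(C)(C)C)CCC(=O)OCc1ccccc1
F6 | step 17 | vinyl triflate (C10–OTf, C9=C10) | COC(=O)C(P(=O)(OC)OC)C[C@@]12C(=O)N(C[C@@H](C)COCc3ccccc3)C[C@@H](CCC=C1OS(=O)(=O)C(F)(F)F)[C@]2(CO[Si](c1ccccc1)(c1ccccc1)C(C)(C)C)CCC(=O)OCc1ccccc1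
F7 | step 17 | divinyl ketone | COC(=O)C(P(=O)(OC)OC)C[C@@]12C(=O)N(C[C@@H](C)COCc3ccccc3)C[C@@H](CCC=C1C(=O)C=C)[C@]2(CO[Si](c1ccccc1)(c1ccccc1)C(C)(C)C)CCC(=O)OCc1ccccc1
F8 | step 17 | cyclopentenone (rings B, C, D; C11=O) | COC(=O)C(P(=O)(OC)OC)C[C@@]12C(=O)N(C[C@@H](C)COCc3ccccc3)C[C@@H](CCC3=C1C(=O)CC3)[C@]2(CO[Si](c1ccccc1)(c1ccccc1)C(C)(C)C)CCC(=O)OCc1ccccc1
F9 | step 20 | C9-vinyl triene | O=C1[C@@]2(CC(C(=O)OC)=C3CCC(C=C)=C32)[C@@](CO[Si](c2ccccc2)(c2ccccc2)C(C)(C)C)(CCC(=O)OCc2ccccc2)[C@H](C=C)CN1C[C@@H](C)COCc2ccccc2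
F10 | step 20 | cycloheptadiene (C7=C8 and C9=C10 in ring C) | COC(=O)C=1C[C@@]23C(=O)N(C[C@@H](C)COCc4ccccc4)C[C@@H](C=CC5=C2C=1CC5)[C@]3(CO[Si](c1ccccc1)(c1ccccc1)C(C)(C)C)CCC(=O)OCc1ccccc1
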